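The rate constants are assumed; no experiment stands behind them.

Before you repeat an earlier run at another temperature, spend a page on what that flask can hold.

    substrate ⇌ other conformer (K1 = 2.1, k1 = 0.0021 s⁻¹, Ea1 = 90.0 kJ mol⁻¹, ΔH1 = 9.00 kJ mol⁻¹)
    substrate → target (k2 = 0.063 s⁻¹, Ea2 = 90.0 kJ mol⁻¹)
    other conformer → isomer of the product (k3 = 0.56 s⁻¹, Ea3 = 74.0 kJ mol⁻¹)
    other conformer ⇌ third conformer (K4 = 0.41, k4 = 1.7 s⁻¹, Ea4 = 68.0 kJ mol⁻¹, ΔH4 = −84.0 kJ mol⁻¹)
    third conformer → third product (k5 = 0.10 s⁻¹, Ea5 = 83.0 kJ mol⁻¹)
    target → over-reaction product (k6 = 1.1 × 10⁻⁴ s⁻¹, Ea6 = 100 kJ mol⁻¹)
    substrate + target → side product (k7 = 0.67 M⁻¹ s⁻¹, Ea7 = 40.0 kJ mol⁻¹)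
    (constants at 35 °C)

in all of them: substrate 0.10 M; time 3.0 min

| run | temperature |
|---|---|
| winter | 35 °C |
| dawn | 85 °C |
| noon | 60 °C |

- in percentages every species weighs as the substrate in it: one side product counts as two
- constants are those at 35 °C; use the activation energies and enthalpies for any other temperature
- in a conversion other conformer counts as not yet reacted; third conformer counts as reacted

* which flask leads in amount of target, in percent of the substrate charged ("all alike" within 1.5 percentage points) (winter / dawn / noon / all alike)
* how much target is there at the end, in percent of the substrate charged: winter
* how much target is there at the end, in percent of the substrate charged: dawn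
* how much target is there at the end, in percent of the substrate charged: noon

**Crowding number.** Substrate makes target at a rate proportional to [substrate], and it destroys target at a rate proportional to [substrate][target]. Since [substrate] stands in both, their contest can be reckoned without the clock. Let ρ be the side step's constant times the charged [substrate], divided by the constant for substrate to target, a selectivity factor: 1.06 in winter, 0.246 at noon and 0.0697 at dawn. It is lower at dawn than at noon because the side step has the smaller activation energy. The leak to the other conformer, ε = 0.0333, is alike in the three flasks because its activation energy equals that of target formation. You may count the leak as lost, because the isomer step far outruns the way back in winter and at dawn.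

**Mean target.** Replace the curve of target by one mean m, as a fraction of the charge. Each substrate spent then yields (1 − ρm)/(1 + ε + ρm) of target, writing 1 for the unit. Each substrate spent yields less target as target builds up, so m, taken over the substrate spent, lies between half its end value and that end value. Half gives my ceiling, an estimate and not a proof, and the end value gives the floor. Target formed, before over-reaction:

- winter: 39.7% to 54.0%
- noon: 69.0% to 79.7%
- dawn: 86.0% to 90.9%

**Over-reaction.** Its constant is 1.1 × 10⁻⁴ s⁻¹ in winter, 0.00206 s⁻¹ at noon and 0.0256 s⁻¹ at dawn. The floor lets it run the whole 3.0 min. The ceiling starts it after 5 lifetimes of substrate, reckoned on the step to target by itself: 79.4 s in winter, 5.69 s at noon, 0.589 s at dawn. My brackets are winter 38.9% to 53.4%, noon 47.7% to 55.7%, and dawn 0.861% to 0.924%. Noon's floor is lower than winter's ceiling, so by hand I cannot rank those two.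

**The forecast.** It names noon, with 50.6% for winter, 0.09% for dawn and 54.8% for noon, on the ground that over-reaction “leaves noon slightly ahead of winter”. Its winter and noon figures stand inside my brackets, while its dawn figure is lower than my floor.

**The flasks.** Noon leads: 54.9% against 50.5% in winter and 0.913% at dawn, each inside its bracket. Dawn holds ten times the forecast's figure, a gap of 0.82 percentage points. Noon's lead over winter of 4.4 points is larger than the margin of 1.5 points.

**Leaner dawn.** Now charge a dawn flask with 0.060 M of substrate, holding the time and the rest. ρ scales with the charge, so it becomes 0.0418. The same two roots and the same over-reaction give a bracket of 0.900% to 0.947%. The flask ends at 0.935% of target, inside it. Its side product stands at 3.72%, against 6.00% in the fuller dawn flask.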